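Amounts first: free monomer at 20 mM outnumbers the initiator of cedar 133 to one, so radicals stay few while chains grow. The hunch that the longer time of oak makes up for its smaller charge can be put to a number.

in all of them: free monomer 20 mM
- zeta: initiator 28 µM; run made earlier
- alpha: initiator 73 µM; run made earlier
- epsilon: initiator 160 µM; run made earlier
- cedar: initiator 150 µM; time 3.0 min
- oak: initiator 40 µM; time 5.0 min

| run | time / min | monomer in chains / % |
|---|---|---|
| zeta | 0.500 | 11 |
| zeta | 1.00 | 16 |
| zeta | 1.50 | 20 |
| zeta | 2.00 | 18 |
| zeta | 2.50 | 25 |
| alpha | 0.200 | 7 |
| alpha | 0.417 | 11 |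
| alpha | 0.667 | 16 |
| alpha | 1.33 | 28 |
| alpha | 2.50 | 39 |
| epsilon | 0.200 | 11 |
| epsilon | 0.667 | 22 |
| epsilon | 1.33 | 34 |
| epsilon | 2.00 | 44 |
| epsilon | 2.50 | 48 |

(each reading ± 2 percentage points)

- a species is counted by the free monomer in it: one homo dimer counts as two
- what was read earlier has a scatter of 2 percentage points, one standard deviation
- what may be going on: initiator -> 2 initiating radical; 2 free monomer -> homo dimer; 2 growing radical -> dead chain; free monomer + initiating radical -> growing radical + monomer in chains; free monomer + growing radical -> monomer in chains + growing radical

- the flask that ends with the higher amount of monomer in chains, in percent of the free monomer charged, or "neither" when 2 percentage points or less lies between them (cedar / oak / neither)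
- final monomer in chains, as a percentage of the free monomer charged, in cedar
- final monomer in chains, as a percentage of the free monomer charged, in oak

Reckon with c(growing radical) held at the balance of its formation and its pairwise termination. That level goes with the root of c(initiator), and free monomer then enters chains by a pseudo-first-order law with a growth rate constant g. The first epsilon reading gives g = 0.583 min⁻¹, a reading that carries the scatter. Scaled by the root, it gives 0.244 min⁻¹ for zeta, whose first reading gives 0.233 min⁻¹.

The curves bend, so add a lumped rival loss, second order in free monomer, with rate b at full charge. Trying b = 1.00 min⁻¹ gives, for the fraction in chains, (g/b) ln(1 + (b/g)(1 − exp(−gt))). That passes 48.9 % at the last epsilon reading, which stands at 48 %.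

Cedar, with g = 0.564 min⁻¹, comes to 50.5 % by this reckoning. Oak, with g = 0.291 min⁻¹, comes to 37.6 %. So cedar ends higher, and the hunch fails.

The forecast, made from the same runs, names cedar, with 51 % and 37 %: “Cedar ends clearly higher”.

The flasks give 52.1 % in cedar and 38.0 % in oak. Free monomer left stands at 25.2 % in cedar and 26.0 % in oak, while homo dimer stands at 22.7 % and 36.0 %. The reckoning carried from g, at 50.5 % for cedar and 37.6 % for oak, stands below the flasks by 1.6 percentage points in cedar and by 0.40 points in oak.

    initiator → 2 initiating radical (k = 0.00650 s⁻¹)
    2 free monomer → homo dimer (k = 0.110 L mol⁻¹ s⁻¹)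
    2 growing radical → dead chain (k = 7.00 × 10⁶ L mol⁻¹ s⁻¹)
    free monomer + initiating radical → growing radical + monomer in chains (k = 4.70 × 10⁵ L mol⁻¹ s⁻¹)
    free monomer + growing radical → monomer in chains + growing radical, rate k5*[growing radical]*[free monomer] (k = 19000 L mol⁻¹ s⁻¹)

A neighbour of cedar charged with 0.060 mM of initiator, read at the same time, has g = 0.357 min⁻¹, and the reckoning gives 37.3 %. The computed flask gives 37.2 %, within 2 points of oak, so at that charge the answer reads neither.

(The earlier runs and the new flask are calculated with constants of no real substance, noise included.)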